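**Plan**

- Target: a tetramer (units 1 to 4 from the top). The retrosynthesis removes sixteen benzyl ethers, cuts C4(unit 2)–C8(unit 3), then cuts O1–C2 and C4a–C4 of unit 2 together, then cuts C4(unit 1)–aryl.
- Enabling feature: ring A of unit 2 is a phloroglucinol ring hung on C4 of unit 1. Its O1/C4a pair is a phenol with a free ortho carbon (an O,C-bisnucleophile), and C4–C3–C2 of ring C has the skeleton of a 3-aryl-2,3-epoxy aldehyde (a 1,3-bis-electrophile). Only O1 lies para to the bond to unit 1.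
- Forward: (+)-catechin is arylated at C4 with phloroglucinol and trimmed to phenol 8, in which only the para oxygen is free. Ring C of unit 2 is annulated onto 8 with cis-epoxy aldehyde 13, which fixes the 4→6 connectivity by construction. The new C4 carbinol is ionized and joined to C8 of a procyanidin B2 block made from (−)-epicatechin; hydrogenolysis ends the route.
- Stereochemistry: units 1, 3 and 4 come from natural (+)-catechin and (−)-epicatechin. C4 of units 1, 2 and 3 is set by attack on flavan C4 cations anti to the 3-OH. C2 and C3 of unit 2 come from a Jacobsen epoxidation of a Z-cinnamate, with inversion at C2 during the annulation.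

Key step: step 10

Remark: the C4 carbinol of 15 is drawn as the expected Felkin–Anh epimer (3,4-cis); its configuration is immaterial because step 14 ionizes this centre.

**Route**

Step 1
Reactants: 1 (+)-catechin
Product: 2 5,7,3',4'-tetra-O-benzyl-(+)-catechin
Conditions: BnBr (4.4 equiv), K2CO3, DMF, 0 °C to rt
Reagents that add atoms: benzyl bromide, BrCc1ccccc1
Why: Williamson etherification of the four phenols under carbonate base, which leaves the less acidic aliphatic 3-OH free.

Step 2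
Reactants: 2 5,7,3',4'-tetra-O-benzyl-(+)-catechin
Product: 3 4β-(2-ethoxyethoxy)-5,7,3',4'-tetra-O-benzylcatechin (2,3-trans-3,4-cis)
Conditions: DDQ (2 equiv), 2-ethoxyethanol (5 equiv), CH2Cl2, rt
Reagents that add atoms: 2-ethoxyethanol, CCOCCO
Why: DDQ benzylic oxidation, in which hydride abstraction from C4 gives the ring A-stabilized cation that the alcohol captures (ether expected pseudo-axial, β); this centre is ionized again in step 3.

Step 3
Reactants: 3 4β-(2-ethoxyethoxy)-5,7,3',4'-tetra-O-benzylcatechin, 4 phloroglucinol (5 equiv)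
Product: 5 5,7,3',4'-tetra-O-benzylcatechin-(4α→2)-phloroglucinol (2,3-trans-3,4-trans)
Conditions: BF3·OEt2 (0.5 equiv), THF/CH2Cl2, −20 to 0 °C
Reagents that add atoms: none
Why: Lewis acid-promoted Friedel–Crafts arylation of the flavan C4 cation by symmetric phloroglucinol (one regioisomer, excess prevents double alkylation), which should enter trans to the 3-OH (4α) as is typical for catechin-type cations.

Step 4
Reactants: 5 5,7,3',4'-tetra-O-benzylcatechin-(4α→2)-phloroglucinol
Product: 6 mono-triisopropylsilyl ether of 5 at the phloroglucinol oxygen para to the flavan bond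
Conditions: iPr3SiCl (1.05 equiv), imidazole, DMF, −20 to 0 °C
Reagents that add atoms: triisopropylsilyl chloride, CC(C)[Si](Cl)(C(C)C)C(C)C
Why: sterically controlled silylation, since the para OH is flanked by two ring hydrogens whereas both ortho OH groups are flanked by the bulky flavan-4-yl group, so the bulky chlorosilane should select the para oxygen.

Step 5
Reactants: 6 para-O-triisopropylsilyl ether
Product: 7 4α-[2,6-bis(benzyloxy)-4-(triisopropylsilyloxy)phenyl]-5,7,3',4'-tetra-O-benzylcatechin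
Conditions: BnBr (2.4 equiv), K2CO3, Bu4NI (0.1 equiv), DMF, rt
Reagents that add atoms: benzyl bromide, BrCc1ccccc1
Why: Williamson etherification of the two remaining phenols; the aryl triisopropylsilyl ether tolerates carbonate in DMF at room temperature and the 3-OH is not alkylated.

Step 6
Reactants: 7 4α-[2,6-bis(benzyloxy)-4-(triisopropylsilyloxy)phenyl]-5,7,3',4'-tetra-O-benzylcatechin
Product: 8 4α-[2,6-bis(benzyloxy)-4-hydroxyphenyl]-5,7,3',4'-tetra-O-benzylcatechin
Conditions: Bu4NF (1.1 equiv), AcOH (1.1 equiv), THF, 0 °C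
Reagents that add atoms: none
Why: fluoride cleavage of the aryl silyl ether driven by the Si–F bond, buffered with acetic acid to protect the electron-rich phenol from oxidation; benzyl ethers are untouched.

Step 7
Reactants: 9 3,4-bis(benzyloxy)benzaldehyde, 10 methyl bis(2,2,2-trifluoroethoxy)phosphorylacetate
Product: 11 methyl (Z)-3-[3,4-bis(benzyloxy)phenyl]prop-2-enoate
Conditions: KN(SiMe3)2, 18-crown-6, THF, −78 °C
Reagents that add atoms: none
Why: Still–Gennari modification of the Horner–Wadsworth–Emmons olefination, in which the electron-poor phosphonate under dissociating conditions eliminates fast from the kinetic adduct and should give the Z-cinnamate.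

Step 8
Reactants: 11 methyl (Z)-3-[3,4-bis(benzyloxy)phenyl]prop-2-enoate
Product: 12 methyl (2S,3S)-3-[3,4-bis(benzyloxy)phenyl]oxirane-2-carboxylate (cis)
Conditions: (S,S)-(salen)MnCl (trivalent manganese; salen = N,N'-bis(3,5-di-tert-butylsalicylidene)-1,2-cyclohexanediamine dianion, 5 mol %), 4-phenylpyridine N-oxide (0.25 equiv), aq. NaOCl (pH 11.3), CH2Cl2, 4 °C
Reagents that add atoms: sodium hypochlorite, [Na+].[O-]Cl
Why: Jacobsen–Katsuki epoxidation of a cis-cinnamate ester, in which the chiral salen ligand selects the alkene face and sets both epoxide centres; the (S,S)-catalyst is chosen by analogy with cis-ethyl cinnamate, which gives the (2R,3R)-glycidate with the (R,R)-catalyst.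

Step 9
Reactants: 12 methyl (2S,3S)-3-[3,4-bis(benzyloxy)phenyl]oxirane-2-carboxylate
Product: 13 (2S,3S)-3-[3,4-bis(benzyloxy)phenyl]oxirane-2-carbaldehyde (cis)
Conditions: iBu2AlH (1.05 equiv), CH2Cl2, −78 °C; MeOH, then aq. KNaC4H4O6
Reagents that add atoms: none
Why: partial ester reduction at −78 °C, where the aluminium hemiacetal (stabilized by the α-oxygen) persists until the quench; the epoxide centres are not touched and the aldehyde is used at once.

Step 10
Reactants: 8 4α-[2,6-bis(benzyloxy)-4-hydroxyphenyl]-5,7,3',4'-tetra-O-benzylcatechin, 13 (2S,3S)-3-[3,4-bis(benzyloxy)phenyl]oxirane-2-carbaldehyde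
Product: 15 octa-O-benzyl catechin-(4α→6)-(2R,3R)-2,3-cis-flavan-3,4-diol (3,4-cis carbinol drawn), via epoxy carbinol adduct 14 (not isolated)
Conditions: Ti(OiPr)4 (1.2 equiv), 4 Å MS, toluene/CH2Cl2, rt, 1 h; then 13 (1.2 equiv), −20 °C to rt; aq. KNaC4H4O6
Reagents that add atoms: none
Why: Proposed new method: the phenol of 8 should exchange onto titanium, and the aryloxytitanium species should bind aldehyde 13 and deliver C4a (ortho to O1) to the carbonyl carbon through a six-membered transition state (ortho-specific hydroxyalkylation of metal phenoxides, Casiraghi type), giving titanium-bound 2,3-epoxy alkoxide 14; there the metal bridges O4 and the epoxide oxygen, and the same phenoxide O1 opens the epoxide at the distal benzylic carbon C2 (titanium-assisted C3-selective opening of 2,3-epoxy alcohols, Caron–Sharpless type), the tandem of these two known reaction types on an epoxy aldehyde being the untested element. Ring C of unit 2 is closed by an intermolecular C4a–C4 bond followed by a 6-endo-tet O1–C2 epoxide opening. C3 is carried over unchanged from 13, C2 is set by stereospecific inversion of the cis-epoxide carbon (giving the 2,3-cis, 2R,3R epicatechin pattern), and C4 by Felkin–Anh addition anti to the epoxide C–O bond (3,4-cis expected, inconsequential because step 14 ionizes C4). The step needs ortho-C attack over O-attack on the aldehyde (titanium template), 6-endo over 5-exo opening (benzylic C2 stabilized by the p-alkoxyaryl group, plus the chelate) and inversion without ionization at C2 (mild, halide-free Lewis acid at or below room temperature). The 4→6 connectivity is secured by the substrate, because O1 is the only free phenol, both carbons ortho to it are equivalent, and it lies para to the bond to unit 1, so the new ring can only fuse with unit 1 on C6. Should O-alkylation at C2 precede C–C bond formation, intramolecular ortho-hydroxyalkylation would converge on the same product.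

Step 11
Reactants: 16 (−)-epicatechin
Product: 17 5,7,3',4'-tetra-O-benzyl-(−)-epicatechin
Conditions: BnBr (4.4 equiv), K2CO3, DMF, 0 °C to rt
Reagents that add atoms: benzyl bromide, BrCc1ccccc1
Why: Williamson etherification of the four phenols, as in step 1, leaving the 3-OH free.

Step 12
Reactants: 17 5,7,3',4'-tetra-O-benzyl-(−)-epicatechin
Product: 18 4β-(2-ethoxyethoxy)-5,7,3',4'-tetra-O-benzylepicatechin (2,3-cis-3,4-trans)
Conditions: DDQ (2 equiv), 2-ethoxyethanol (5 equiv), CH2Cl2, rt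
Reagents that add atoms: 2-ethoxyethanol, CCOCCO
Why: DDQ benzylic oxidation as in step 2; in the 2,3-cis series the alcohol enters anti to both the 3-OH and the 2-aryl group (4β).

Step 13
Reactants: 18 4β-(2-ethoxyethoxy)-5,7,3',4'-tetra-O-benzylepicatechin, 17 5,7,3',4'-tetra-O-benzyl-(−)-epicatechin (4 equiv)
Product: 19 octa-O-benzyl procyanidin B2 [tetra-O-benzylepicatechin-(4β→8)-tetra-O-benzylepicatechin]
Conditions: TMSOTf (0.1 equiv), CH2Cl2, −78 °C
Reagents that add atoms: none
Why: TMSOTf-catalysed Friedel–Crafts coupling of the flavan C4 cation with C8 of 17 (more accessible than C6), where attack anti to the 3-OH sets C4 as 4β and excess 17 suppresses oligomerization.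

Step 14
Reactants: 15 octa-O-benzyl catechin-(4α→6)-flavan-3,4-diol, 19 octa-O-benzyl procyanidin B2 (3 equiv)
Product: 20 hexadeca-O-benzyl derivative of the target
Conditions: TMSOTf (0.2 equiv), 4 Å MS, CH2Cl2, −40 °C
Reagents that add atoms: none
Why: Lewis acid-mediated dehydrative condensation of a flavan-3,4-diol with a nucleophilic flavan, in which the C4 carbinol of unit 2 ionizes with loss of water (taken up by the sieves) to a cation stabilized by O1 and the 5,7-oxygens and is attacked by C8 of the upper unit of 19 from the β face, anti to the 3-OH and the 2-aryl group (4β), with excess 19 limiting self-condensation.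

Step 15
Reactants: 20 hexadeca-O-benzyl tetramer
Product: 21 CNP0228086.1
Conditions: H2 (1 atm), Pd(OH)2/C, THF/MeOH/H2O, rt
Reagents that add atoms: none
Why: hydrogenolysis of the sixteen aryl benzyl ethers under neutral conditions, which leave the acid-sensitive interflavan bonds and all stereocentres untouched.

**Compound list**

1 | (+)-catechin, (2R,3S) | Oc1cc(O)c2c(c1)O[C@H](c1ccc(O)c(O)c1)[C@@H](O)C2 | starting material
2 | 5,7,3',4'-tetra-O-benzyl-(+)-catechin | c1ccccc1COc1cc(OCc3ccccc3)c2c(c1)O[C@H](c1ccc(OCc3ccccc3)c(OCc3ccccc3)c1)[C@@H](O)C2 | intermediate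
3 | 4β-(2-ethoxyethoxy)-5,7,3',4'-tetra-O-benzylcatechin (3,4-cis) | c1ccccc1COc1cc(OCc3ccccc3)c2c(c1)O[C@H](c1ccc(OCc3ccccc3)c(OCc3ccccc3)c1)[C@@H](O)[C@H]2OCCOCC | intermediate
4 | phloroglucinol | Oc1cc(O)cc(O)c1 | starting material
5 | 5,7,3',4'-tetra-O-benzylcatechin-(4α→2)-phloroglucinol (3,4-trans) | c1ccccc1COc1cc(OCc3ccccc3)c2c(c1)O[C@H](c1ccc(OCc3ccccc3)c(OCc3ccccc3)c1)[C@@H](O)[C@@H]2c1c(O)cc(O)cc1O | intermediate
6 | para-O-triisopropylsilyl ether of 5 | c1ccccc1COc1cc(OCc3ccccc3)c2c(c1)O[C@H](c1ccc(OCc3ccccc3)c(OCc3ccccc3)c1)[C@@H](O)[C@@H]2c1c(O)cc(O[Si](C(C)C)(C(C)C)C(C)C)cc1O | intermediate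
7 | 4α-[2,6-bis(benzyloxy)-4-(triisopropylsilyloxy)phenyl]-5,7,3',4'-tetra-O-benzylcatechin | c1ccccc1COc1cc(OCc3ccccc3)c2c(c1)O[C@H](c1ccc(OCc3ccccc3)c(OCc3ccccc3)c1)[C@@H](O)[C@@H]2c1c(OCc3ccccc3)cc(O[Si](C(C)C)(C(C)C)C(C)C)cc1OCc1ccccc1 | intermediate
8 | 4α-[2,6-bis(benzyloxy)-4-hydroxyphenyl]-5,7,3',4'-tetra-O-benzylcatechin | c1ccccc1COc1cc(OCc3ccccc3)c2c(c1)O[C@H](c1ccc(OCc3ccccc3)c(OCc3ccccc3)c1)[C@@H](O)[C@@H]2c1c(OCc3ccccc3)cc(O)cc1OCc1ccccc1 | intermediate
9 | 3,4-bis(benzyloxy)benzaldehyde | O=Cc1ccc(OCc2ccccc2)c(OCc2ccccc2)c1 | starting material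
10 | methyl bis(2,2,2-trifluoroethoxy)phosphorylacetate | COC(=O)CP(=O)(OCC(F)(F)F)OCC(F)(F)F | starting material
11 | methyl (Z)-3-[3,4-bis(benzyloxy)phenyl]prop-2-enoate | COC(=O)/C=C\c1ccc(OCc2ccccc2)c(OCc2ccccc2)c1 | intermediate
12 | methyl (2S,3S)-3-[3,4-bis(benzyloxy)phenyl]oxirane-2-carboxylate (cis) | COC(=O)[C@H]1O[C@H]1c1ccc(OCc2ccccc2)c(OCc2ccccc2)c1 | intermediate
13 | (2S,3S)-3-[3,4-bis(benzyloxy)phenyl]oxirane-2-carbaldehyde (cis) | O=C[C@H]1O[C@H]1c1ccc(OCc2ccccc2)c(OCc2ccccc2)c1 | intermediate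
14 | ortho-hydroxyalkylation adduct of 8 and 13: 8 carrying a hydroxy(cis-3-aryloxiran-2-yl)methyl group on the carbon ortho to the phenol (present as its titanium alkoxide, drawn metal-free) | c1ccccc1COc1cc(OCc3ccccc3)c2c(c1)O[C@H](c1ccc(OCc3ccccc3)c(OCc3ccccc3)c1)[C@@H](O)[C@@H]2c1c(OCc3ccccc3)cc(O)c([C@@H](O)[C@H]4O[C@H]4c4ccc(OCc5ccccc5)c(OCc5ccccc5)c4)c1OCc1ccccc1 | intermediate (not isolated)
15 | octa-O-benzyl catechin-(4α→6)-(2R,3R)-2,3-cis-flavan-3,4-diol (3,4-cis drawn) | c1ccccc1COc1cc(OCc3ccccc3)c2c(c1)O[C@H](c1ccc(OCc3ccccc3)c(OCc3ccccc3)c1)[C@@H](O)[C@@H]2c1c(OCc3ccccc3)cc2c(c1OCc1ccccc1)[C@@H](O)[C@@H](O)[C@@H](c1ccc(OCc3ccccc3)c(OCc3ccccc3)c1)O2 | intermediate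
16 | (−)-epicatechin, (2R,3R) | Oc1cc(O)c2c(c1)O[C@H](c1ccc(O)c(O)c1)[C@H](O)C2 | starting material
17 | 5,7,3',4'-tetra-O-benzyl-(−)-epicatechin | c1ccccc1COc1cc(OCc3ccccc3)c2c(c1)O[C@H](c1ccc(OCc3ccccc3)c(OCc3ccccc3)c1)[C@H](O)C2 | intermediate
18 | 4β-(2-ethoxyethoxy)-5,7,3',4'-tetra-O-benzylepicatechin (3,4-trans) | c1ccccc1COc1cc(OCc3ccccc3)c2c(c1)O[C@H](c1ccc(OCc3ccccc3)c(OCc3ccccc3)c1)[C@H](O)[C@H]2OCCOCC | intermediate
19 | octa-O-benzyl procyanidin B2 | c1ccccc1COc1cc(OCc3ccccc3)c2c(c1)O[C@H](c1ccc(OCc3ccccc3)c(OCc3ccccc3)c1)[C@H](O)[C@H]2c1c(OCc3ccccc3)cc(OCc3ccccc3)c2c1O[C@H](c1ccc(OCc3ccccc3)c(OCc3ccccc3)c1)[C@H](O)C2 | intermediate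
20 | hexadeca-O-benzyl derivative of the target | c1ccccc1COc1cc(OCc4ccccc4)c2c(c1)O[C@H](c1ccc(OCc4ccccc4)c(OCc4ccccc4)c1)[C@@H](O)[C@@H]2c1c(OCc4ccccc4)cc2c(c1OCc1ccccc1)[C@H](c1c(OCc4ccccc4)cc(OCc4ccccc4)c3c1O[C@H](c1ccc(OCc4ccccc4)c(OCc4ccccc4)c1)[C@H](O)[C@H]3c1c(OCc4ccccc4)cc(OCc4ccccc4)c3c1O[C@H](c1ccc(OCc4ccccc4)c(OCc4ccccc4)c1)[C@H](O)C3)[C@@H](O)[C@@H](c1ccc(OCc4ccccc4)c(OCc4ccccc4)c1)O2 | intermediate
21 | CNP0228086.1 | Oc1cc(O)c2c(c1)O[C@H](c1ccc(O)c(O)c1)[C@@H](O)[C@@H]2c1c(O)cc2c(c1O)[C@H](c1c(O)cc(O)c3c1O[C@H](c1ccc(O)c(O)c1)[C@H](O)[C@H]3c1c(O)cc(O)c3c1O[C@H](c1ccc(O)c(O)c1)[C@H](O)C3)[C@@H](O)[C@@H](c1ccc(O)c(O)c1)O2 | target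

**Step count and risks**

Total step count: 15. Longest linear sequence: 9 steps (steps 1 to 6, 10, 14, 15).

Steps most likely to fail:

1. Step 10 (proposed new method). The titanium-bound adduct may ionize at C2 before ring closure, which would erase the cis relationship. It may also open at C3 in the 5-exo mode, or the hindered ortho carbon may fail to capture the aldehyde. Fallback with known chemistry, setting out from 3 and 17 and returning at 21: the pyran annulation is abandoned and the 4→6 bond is made on an intact epicatechin under a bromine cap. NBS in CH2Cl2 at −78 °C converts 17 into 8-bromo-5,7,3',4'-tetra-O-benzylepicatechin F1. TMSOTf-promoted coupling of 3 with F1, whose only free ring A position is C6, should give 8-bromo-octa-O-benzyl catechin-(4α→6)-epicatechin F2. DDQ with 2-ethoxyethanol oxidizes the only benzylic CH2 (C4 of the lower unit) to the 4β-(2-ethoxyethoxy) ether F3. TMSOTf coupling of F3 with excess 19 gives the 8-bromo hexadeca-O-benzyl tetramer F4. Hydrogenolysis over Pd(OH)2/C with Et3N removes the benzyl groups and the bromine and gives 21.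

2. Step 14. The cation of 15 may be captured by the free ring A positions of another molecule of 15 (self-condensation), or by a C6 position of 19 instead of C8. Fallback, setting out from 15 and 17 and returning at 20: the chain is grown one unit at a time with the cheap monomer in large excess. TMSOTf coupling of 15 with 17 (8 equiv) should give the dodeca-O-benzyl trimer F5. DDQ with 2-ethoxyethanol oxidizes the only CH2 (C4 of the new bottom unit) to the 4β-(2-ethoxyethoxy) trimer F6. TMSOTf coupling of F6 with 17 (8 equiv) gives 20.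

3. Step 4. Site selection among the three phenols may be poor, or the silyl group may migrate or be lost during the benzylation of step 5. Fallback, setting out from 3 and returning at 7: the oxygens are differentiated before the C–C bond is made. Commercial 3,5-bis(benzyloxy)phenol F7 is silylated with iPr3SiCl and imidazole to [3,5-bis(benzyloxy)phenoxy]triisopropylsilane F8. TMSOTf-catalysed Friedel–Crafts reaction of 3 with F8 should then give 7 directly, because the bulky silyloxy group shields its two ortho carbons and leaves the carbon between the benzyloxy groups to react.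

**Further compounds**

F1 | step 10 | 8-bromo-5,7,3',4'-tetra-O-benzylepicatechin | c1ccccc1COc1cc(OCc3ccccc3)c2c(c1Br)O[C@H](c1ccc(OCc3ccccc3)c(OCc3ccccc3)c1)[C@H](O)C2
F2 | step 10 | 8-bromo-octa-O-benzyl catechin-(4α→6)-epicatechin | c1ccccc1COc1cc(OCc3ccccc3)c2c(c1)O[C@H](c1ccc(OCc3ccccc3)c(OCc3ccccc3)c1)[C@@H](O)[C@@H]2c1c(OCc3ccccc3)c(Br)c2c(c1OCc1ccccc1)C[C@@H](O)[C@@H](c1ccc(OCc3ccccc3)c(OCc3ccccc3)c1)O2
F3 | step 10 | 4β-(2-ethoxyethoxy) derivative of F2 at the lower unit | c1ccccc1COc1cc(OCc3ccccc3)c2c(c1)O[C@H](c1ccc(OCc3ccccc3)c(OCc3ccccc3)c1)[C@@H](O)[C@@H]2c1c(OCc3ccccc3)c(Br)c2c(c1OCc1ccccc1)[C@H](OCCOCC)[C@@H](O)[C@@H](c1ccc(OCc3ccccc3)c(OCc3ccccc3)c1)O2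
F4 | step 10 | 8-bromo (unit 2) hexadeca-O-benzyl tetramer | c1ccccc1COc1cc(OCc4ccccc4)c2c(c1)O[C@H](c1ccc(OCc4ccccc4)c(OCc4ccccc4)c1)[C@@H](O)[C@@H]2c1c(OCc4ccccc4)c(Br)c2c(c1OCc1ccccc1)[C@H](c1c(OCc4ccccc4)cc(OCc4ccccc4)c3c1O[C@H](c1ccc(OCc4ccccc4)c(OCc4ccccc4)c1)[C@H](O)[C@H]3c1c(OCc4ccccc4)cc(OCc4ccccc4)c3c1O[C@H](c1ccc(OCc4ccccc4)c(OCc4ccccc4)c1)[C@H](O)C3)[C@@H](O)[C@@H](c1ccc(OCc4ccccc4)c(OCc4ccccc4)c1)O2
F5 | step 14 | dodeca-O-benzyl catechin-(4α→6)-epicatechin-(4β→8)-epicatechin | c1ccccc1COc1cc(OCc4ccccc4)c2c(c1)O[C@H](c1ccc(OCc4ccccc4)c(OCc4ccccc4)c1)[C@@H](O)[C@@H]2c1c(OCc4ccccc4)cc2c(c1OCc1ccccc1)[C@H](c1c(OCc4ccccc4)cc(OCc4ccccc4)c3c1O[C@H](c1ccc(OCc4ccccc4)c(OCc4ccccc4)c1)[C@H](O)C3)[C@@H](O)[C@@H](c1ccc(OCc4ccccc4)c(OCc4ccccc4)c1)O2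
F6 | step 14 | 4β-(2-ethoxyethoxy) derivative of F5 at the bottom unit | c1ccccc1COc1cc(OCc4ccccc4)c2c(c1)O[C@H](c1ccc(OCc4ccccc4)c(OCc4ccccc4)c1)[C@@H](O)[C@@H]2c1c(OCc4ccccc4)cc2c(c1OCc1ccccc1)[C@H](c1c(OCc4ccccc4)cc(OCc4ccccc4)c3c1O[C@H](c1ccc(OCc4ccccc4)c(OCc4ccccc4)c1)[C@H](O)[C@H]3OCCOCC)[C@@H](O)[C@@H](c1ccc(OCc4ccccc4)c(OCc4ccccc4)c1)O2
F7 | step 4 | 3,5-bis(benzyloxy)phenol | Oc1cc(OCc2ccccc2)cc(OCc2ccccc2)c1
F8 | step 4 | [3,5-bis(benzyloxy)phenoxy]triisopropylsilane | CC(C)[Si](Oc1cc(OCc2ccccc2)cc(OCc2ccccc2)c1)(C(C)C)C(C)C
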